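## Analysis of the target

- CNP0335608.0 (21) is an achiral triaryl bis-ether: three six-membered carbocycles joined by two ether oxygens, with no stereocentre and no ring fusion.
- Ring A is a 2-isopropyl-4-methoxy-5-methylphenyl group (A1 oxygen, A2 isopropyl, A4 methoxy, A5 methyl). Ring B carries B1 O–ring A, B2 methyl, B3 methoxy, B4 H, B5 isopropyl and B6 O–ring C. Ring C is a 1,4-benzoquinone with carbonyls at C1 and C4, the aryloxy group at C2, methyl at C3, H at C5 and isopropyl at C6.
- The two ether oxygens stand on the neighbouring carbons B1 and B6, and B6 is also flanked by the B5 isopropyl group, so the B6–O–C2 linkage is the most crowded bond.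
- The 2-aryloxyquinone is a vinylogous aryl ester: electrophilic, reducible, and incompatible with organolithium bases and with hot basic copper couplings. Ring C therefore has to travel as a protected phenol and be oxidised last.
- The A4 and B3 methyl ethers must survive to the end, so the ring C oxygen needs a protecting group that is orthogonal to methyl.
- The difficulty is regiochemical: three electron-rich rings of similar reactivity, each with four or five substituents.
- The plan rests on one feature. Without their methyl groups, rings B and C show the same 1,3-dioxygen-5-isopropyl pattern (B1/B3 with B5; C2/C4 with C6). The methyl-bearing carbons B2 and C3 are each the one ring carbon lying between two oxygen-bearing carbons, which is the most acidic aryl C–H position of its ring.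

## Retrosynthetic reasoning

**21 ⇒ 20.** The last disconnection removes the C1 carbonyl oxygen. The quinone is traced to phenol 20, which has the hydroxyl at C4 and a hydrogen at C1, para to it. The aryloxyquinone tolerates neither bases nor nucleophiles, so it is made last. The forward reaction has to oxygenate C1 of ring C only; rings A and B have no free hydroxyl group and stay out of a phenoxyl-radical pathway.

**20 ⇒ 19.** The C4 hydroxyl is masked as a methoxymethyl ether. This acetal comes off under mild acid in the presence of the two methyl ethers and the two diaryl ethers. Before that, it is the strongest coordinating group of the key step.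

**19 ⇒ 17 + 12.** The B2–CH3 and C3–CH3 bonds are cut together. Each carbon lies between two oxygen-bearing carbons, so both bonds can be made in one pot from the dilithio species 18 and 12. The gain is that 17 holds rings B and C with the same substitution pattern, so no methyl regiochemistry has to be carried through the ether couplings. The forward step has to metalate exactly B2 and C3.

**17 ⇒ 16 + 10.** The B6–O bond is cut, not the O–C2 bond, so the oxygen stays with ring C. Then 10 is a simple, unhindered phenol, and the halogen sits on ring B, where electrophilic substitution can place it. The forward reaction is a copper-catalysed arylation of 10 by a bromide flanked on both sides; this is the most demanding bond formation before the key step.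

**16 ⇒ 15.** The B6–Br bond is cut. B6 is para to the B3 methoxy group on the resorcinol-type ring B, the most activated ring of 15. The forward bromination should therefore prefer B6 over B4, B2 and ring A.

**15 ⇒ 14 + 5.** The A1–O bond is cut with the oxygen left on ring B. The halide goes on ring A because the position para to the methoxy group of 13 is halogenated without ambiguity, and 5 is again an unhindered phenol.

**14 ⇒ 13 ⇒ 11 + 12.** The iodide comes from para-iodination of 13, the methyl ether of the terpene phenol 11. Compound 11 already holds the methyl and isopropyl groups of ring A in the right 1,4-relation.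

**5 ⇒ 2 ⇒ 1 and 10 ⇒ 7 ⇒ 1 + 6.** The two phenols are the monomethyl and the mono(methoxymethyl) ether of the same symmetric ring. They are traced to the enol ethers 2 and 7 of dione 1. A 1,3-dione has only one enol hydroxyl, so mono-O-alkylation is inherent and no statistical protection is needed. The forward aromatization removes two hydrogens by way of the silyl dienol ethers 3 and 8 and the aryl silyl ethers 4 and 9.

## Alternatives that were turned down

**Alternative 1:** Ring C is cut at C2–C3 and C6–C1 and traced to a Diels–Alder reaction.
- Forward key step: the (2Z,4E)-siloxydiene A2 and the (E)-nitrovinyl ether A3, itself made from the ring A–ring B phenol A4, would combine to the nitrocyclohexene A1. Its four stereocentres are all erased later. Loss of the silyl group, loss of the nitro group as nitrite and a dehydrogenation would then give ring C at the phenol level.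
- For it: the para relation of silyloxy (C4) and nitro (C1) in the cycloaddition places methyl, aryloxy and isopropyl correctly in one step. The crowded B6–O bond is made as an O–vinyl and not an O–aryl bond. Ring C needs no organolithium chemistry, and on that point it is the gentler plan.
- Against it: A3 is a push–pull alkene whose aryloxy donor raises the LUMO, and A2 has only one activating oxygen and two terminal substituents. The cycloaddition should be slow and compete with the heterodiene reactivity of the nitroalkene.
- Against it: in A1 the aryloxy group on C2 is β to the nitronate carbon C1 and, after enol ether hydrolysis, β to the C4 ketone through C3. Each basic or acidic step needed for aromatization can expel the ring A–ring B fragment by E1cB elimination.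
- Against it: A4 already needs the A–B ether, the B2 methyl group and an oxygen at B6, so ring B is not simplified.
- Comparison: the chosen route keeps ring C aromatic throughout, makes both methyl bonds in one operation and should be several steps shorter, at the price of one hindered copper coupling.

**Alternative 2:** Ring B is cut at B3–B4 and built by a Moore–Liebeskind ring expansion.
- Forward key step: thermolysis of the 4-alkenyl-4-(methoxymethoxy)cyclobutenone A6 opens it to a dienylketene. Its 6π closure and tautomerization give the hydroquinone derivative A5, with B3–OH free and B6–O protected.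
- For it: every substituent of ring B, including the B2 methyl group, arrives regiochemically fixed by the way the four-membered ring is assembled, and the B3 and B6 oxygens come out differentiated. Here it is stronger than the chosen route, which relies on directing effects in one bromination.
- Against it: A6 needs a four-membered-ring dione that already carries methyl and the ring A aryloxy group, a regioselective addition of a branched alkenylmetal, and protection of a hindered tertiary alkoxide.
- Against it: after the ring expansion, B3–OH must be methylated, B6–O unmasked and the same hindered B6–O–C2 ether still made. Ring C, with its own methyl group, is not addressed at all, so the step count is clearly higher.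
- Comparison: the chosen route offers a ring B that starts as a six-membered ring, one dione for rings B and C, and one step for both methyl groups.

**Alternative 3:** Ring C is cut at C3–C4, C1–C2 and C4–C5 (Danheiser benzannulation).
- Forward key step: heating 3-isopropylcyclobutenone A8 with the 1-propynyl ether A9 of phenol A4 would give phenol A7, which is identical with 20. The sequence is vinylketene formation, (2+2) cycloaddition, 4π opening, 6π closure and tautomerization.
- For it: ring C is created with hydroxyl, methyl, aryloxy and isopropyl in their final places in one thermal step, with no protecting group and no metal-mediated coupling to a ring C partner. It lands one step before the target and is the most convergent of the four plans for ring C.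
- Against it: A9 must be made from the doubly ortho-substituted phenol A4 by a multistep ynol ether synthesis. A4 itself contains the A–B ether, the B2 methyl group and the B6 oxygen, whose introduction costs as much as the chemistry it replaces.
- Against it: aryl ynol ethers are weaker ketenophiles than alkyl or silyl ynol ethers, so dimerization of the vinylketene from A8 competes. A8 is volatile and is itself several steps from commercial materials.
- Comparison: the chosen route is weaker in convergence but uses only bench-stable intermediates. Its single metalation step also delivers the B2 methyl group that this alternative has to introduce separately.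

Key step: step 10

Remark: the target has no stereocentre. Compounds 2, 3, 7 and 8 each carry one stereocentre at the isopropyl-bearing ring carbon; they are used as racemates and lose it on aromatization.

## Route

Step 1
Reactants: 1 5-isopropylcyclohexane-1,3-dione
Product: 2 3-methoxy-5-isopropylcyclohex-2-en-1-one (racemic)
Conditions: MeOH, TsOH·H2O (cat.), 3 Å MS, reflux
Reagents that add atoms: methanol, CO
Why: Acid-catalysed vinylogous esterification; the dione reacts through its single enol hydroxyl, so exactly one oxygen is methylated and the mono-ether pattern of ring B is fixed without a statistical alkylation.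

Step 2
Reactants: 2 3-methoxy-5-isopropylcyclohex-2-en-1-one
Product: 5 3-isopropyl-5-methoxyphenol, via silyl dienol ether 3 (not isolated), via aryl silyl ether 4 (not isolated)
Conditions: LiN(iPr)2, THF, −78 °C; Me3SiCl, −78 °C → rt; then DDQ, 2,6-lutidine, CH2Cl2, 0 °C → rt; then K2CO3, MeOH, rt
Reagents that add atoms: chlorotrimethylsilane, C[Si](C)(C)Cl (its atoms stay only in 3 and 4)
Why: Kinetic α′-deprotonation and O-silylation give the cyclohexa-1,3-diene 3; DDQ abstracts an allylic hydride and the cation loses a proton (dehydrogenative aromatization of a cyclohexadiene), and methanolysis of 4 frees the phenol. Either direction of enolization leads to the same arene, so enolate regiochemistry does not matter.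

Step 3
Reactants: 1 5-isopropylcyclohexane-1,3-dione; 6 chloromethyl methyl ether
Product: 7 5-isopropyl-3-(methoxymethoxy)cyclohex-2-en-1-one (racemic)
Conditions: iPr2NEt, CH2Cl2, 0 °C → rt
Reagents that add atoms: none
Why: O-Alkylation of the dione enolate by the hard, oxocarbenium-like electrophile gives the vinylogous methoxymethyl ester; as in step 1, only one oxygen can react.

Step 4
Reactants: 7 5-isopropyl-3-(methoxymethoxy)cyclohex-2-en-1-one
Product: 10 3-isopropyl-5-(methoxymethoxy)phenol, via silyl dienol ether 8 (not isolated), via aryl silyl ether 9 (not isolated)
Conditions: LiN(iPr)2, THF, −78 °C; Me3SiCl, −78 °C → rt; then DDQ, 2,6-lutidine, CH2Cl2, 0 °C → rt; then K2CO3, MeOH, rt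
Reagents that add atoms: chlorotrimethylsilane, C[Si](C)(C)Cl (its atoms stay only in 8 and 9)
Why: Same enolization–silylation–DDQ aromatization as in step 2; the conditions are basic or buffered throughout, so the acetal should survive, and carbonate-mediated methanolysis removes only the silyl group.

Step 5
Reactants: 11 carvacrol (5-isopropyl-2-methylphenol); 12 iodomethane
Product: 13 carvacrol methyl ether (4-isopropyl-2-methoxy-1-methylbenzene)
Conditions: K2CO3, acetone, reflux
Reagents that add atoms: none
Why: Williamson etherification of the phenoxide.

Step 6
Reactants: 13 carvacrol methyl ether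
Product: 14 1-iodo-2-isopropyl-4-methoxy-5-methylbenzene
Conditions: NIS, CF3CO2H (cat.), MeCN, rt
Reagents that add atoms: N-iodosuccinimide, O=C1CCC(=O)N1I
Why: Electrophilic aromatic iodination goes para to the methoxy group, at the carbon next to the isopropyl group; the only free ortho site is flanked by methoxy and isopropyl and is less reactive.

Step 7
Reactants: 14 1-iodo-2-isopropyl-4-methoxy-5-methylbenzene; 5 3-isopropyl-5-methoxyphenol
Product: 15 ring A–ring B diaryl ether 1-(3-isopropyl-5-methoxyphenoxy)-2-isopropyl-4-methoxy-5-methylbenzene
Conditions: CuI (10 mol%), picolinic acid (20 mol%), K3PO4, DMSO, 90 °C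
Reagents that add atoms: none
Why: Ligand-accelerated Ullmann diaryl ether synthesis; the phenoxide of 5 on monovalent copper adds to the C–I bond and reductive elimination forms A1–O. The iodide is used because the ortho-isopropyl, para-methoxy ring is a slow electrophile, and phenol 5 is unhindered.

Step 8
Reactants: 15 ring A–ring B diaryl ether
Product: 16 2-bromo-1-isopropyl-3-(2-isopropyl-4-methoxy-5-methylphenoxy)-5-methoxybenzene (bromine at B6)
Conditions: NBS (1.0 equiv), MeCN, −20 → 0 °C, dark
Reagents that add atoms: N-bromosuccinimide, O=C1CCC(=O)N1Br
Why: Electrophilic aromatic bromination of the most activated ring; every free position of ring B is ortho or para to both oxygens, those of ring A to one only. Within ring B the methoxy group is the stronger para director, which points to B6 over B4 (para to aryloxy) and B2 (ortho to both); bromine is used here because the smaller electrophile tolerates the flanked site.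

Step 9
Reactants: 16 B6 bromide of the ring A–ring B ether; 10 3-isopropyl-5-(methoxymethoxy)phenol
Product: 17 triaryl ether 1-isopropyl-2-[3-isopropyl-5-(methoxymethoxy)phenoxy]-3-(2-isopropyl-4-methoxy-5-methylphenoxy)-5-methoxybenzene
Conditions: CuI (20 mol%), picolinic acid (40 mol%), K3PO4, DMSO, 110 °C
Reagents that add atoms: none
Why: Ullmann diaryl ether synthesis with the picolinic acid ligand system used for ortho-substituted partners; the unhindered phenoxide of 10 is the nucleophile and the B6 bromide the electrophile. The acetal is stable to phosphate base in DMSO.

Step 10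
Reactants: 17 triaryl ether (ring C as methoxymethyl ether); 12 iodomethane
Product: 19 1-isopropyl-2-[5-isopropyl-3-(methoxymethoxy)-2-methylphenoxy]-3-(2-isopropyl-4-methoxy-5-methylphenoxy)-5-methoxy-4-methylbenzene, via dilithio triaryl ether 18 (not isolated)
Conditions: n-BuLi (2.4 equiv), TMEDA, THF, −20 → 0 °C; then MeI (excess), −78 °C → rt
Reagents that add atoms: n-butyllithium, [Li]CCCC (lithium stays only in 18)
Why: The base is pre-coordinated by the two oxygen substituents that flank B2–H (B1 aryloxy, B3 methoxy) and C3–H (C2 aryloxy, C4 methoxymethoxy); deprotonation inside this complex, helped by the inductive acidification from two ortho oxygens, should give the dilithio species 18. The closest known reaction is the 2-lithiation and alkylation of 1,3-dimethoxybenzene and of resorcinol methoxymethyl ethers, run here on two rings of one molecule. The two carbanions sit on different, non-conjugated rings, so the second metalation meets no dianion penalty. Iodomethane then alkylates each aryl–lithium bond by SN2 attack at carbon, forming B2–CH3 and C3–CH3. No ring is closed and no stereocentre is formed. The step needs selectivity for the doubly flanked positions over the singly activated ring sites (B4, C5, C1, A3, A6) and over the benzylic A5 methyl and isopropyl C–H bonds; only B2 and C3 offer two-point coordination, the ring sites next to an isopropyl group are shielded, and lateral metalation needs stronger bases. Holding the base near 2.4 equivalents at or below 0 °C should prevent a third metalation, and ortho-lithiated diaryl ethers do not eliminate to arynes at this temperature.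

Step 11
Reactants: 19 dimethylated triaryl ether (ring C as methoxymethyl ether)
Product: 20 3-[6-isopropyl-2-(2-isopropyl-4-methoxy-5-methylphenoxy)-4-methoxy-3-methylphenoxy]-5-isopropyl-2-methylphenol
Conditions: HCl (cat.), MeOH, 50 °C
Reagents that add atoms: none
Why: Acid-catalysed acetal exchange; protonation of the acetal, loss of the phenol and capture of the methoxymethyl cation by methanol. Aryl methyl ethers and diaryl ethers are inert to dilute acid.

Step 12
Reactants: 20 ring C phenol
Product: 21 CNP0335608.0, 2-[6-isopropyl-2-(2-isopropyl-4-methoxy-5-methylphenoxy)-4-methoxy-3-methylphenoxy]-6-isopropyl-3-methylcyclohexa-2,5-diene-1,4-dione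
Conditions: Co(salen) (C16H14CoN2O2, 10 mol%), O2 (1 atm), MeCN, rt
Reagents that add atoms: dioxygen, O=O
Why: Cobalt–salen catalysed aerobic oxidation of a phenol with a free para position; the superoxo complex of trivalent cobalt abstracts the phenolic hydrogen, the phenoxyl radical is oxygenated at C1 and the peroxide collapses to the quinone. Phenol 20 has the 2,3,5-trisubstitution for which this oxidation is known to give p-quinones, and rings A and B have no free hydroxyl group.

## Compound list

1 | 5-isopropylcyclohexane-1,3-dione | CC(C)C1CC(=O)CC(=O)C1 | starting material
2 | 3-methoxy-5-isopropylcyclohex-2-en-1-one (racemic) | COC1=CC(=O)CC(C(C)C)C1 | intermediate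
3 | 1-methoxy-5-isopropyl-3-(trimethylsilyloxy)cyclohexa-1,3-diene (racemic) | COC1=CC(O[Si](C)(C)C)=CC(C(C)C)C1 | intermediate
4 | (3-isopropyl-5-methoxyphenoxy)trimethylsilane | COc1cc(O[Si](C)(C)C)cc(C(C)C)c1 | intermediate
5 | 3-isopropyl-5-methoxyphenol | COc1cc(O)cc(C(C)C)c1 | intermediate
6 | chloromethyl methyl ether | COCCl | starting material
7 | 5-isopropyl-3-(methoxymethoxy)cyclohex-2-en-1-one (racemic) | COCOC1=CC(=O)CC(C(C)C)C1 | intermediate
8 | 5-isopropyl-1-(methoxymethoxy)-3-(trimethylsilyloxy)cyclohexa-1,3-diene (racemic) | COCOC1=CC(O[Si](C)(C)C)=CC(C(C)C)C1 | intermediate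
9 | [3-isopropyl-5-(methoxymethoxy)phenoxy]trimethylsilane | COCOc1cc(O[Si](C)(C)C)cc(C(C)C)c1 | intermediate
10 | 3-isopropyl-5-(methoxymethoxy)phenol | COCOc1cc(O)cc(C(C)C)c1 | intermediate
11 | carvacrol (5-isopropyl-2-methylphenol) | Cc1ccc(C(C)C)cc1O | starting material
12 | iodomethane | CI | starting material
13 | carvacrol methyl ether (4-isopropyl-2-methoxy-1-methylbenzene) | COc1cc(C(C)C)ccc1C | intermediate
14 | 1-iodo-2-isopropyl-4-methoxy-5-methylbenzene | COc1cc(C(C)C)c(I)cc1C | intermediate
15 | 1-(3-isopropyl-5-methoxyphenoxy)-2-isopropyl-4-methoxy-5-methylbenzene | COc1cc(C(C)C)c(Oc2cc(OC)cc(C(C)C)c2)cc1C | intermediate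
16 | 2-bromo-1-isopropyl-3-(2-isopropyl-4-methoxy-5-methylphenoxy)-5-methoxybenzene | COc1cc(C(C)C)c(Oc2cc(OC)cc(C(C)C)c2Br)cc1C | intermediate
17 | 1-isopropyl-2-[3-isopropyl-5-(methoxymethoxy)phenoxy]-3-(2-isopropyl-4-methoxy-5-methylphenoxy)-5-methoxybenzene | COc1cc(C(C)C)c(Oc2cc(OC)cc(C(C)C)c2Oc2cc(OCOC)cc(C(C)C)c2)cc1C | intermediate
18 | B2,C3-dilithio derivative of 17 | COc1cc(C(C)C)c(Oc2c([Li])c(OC)cc(C(C)C)c2Oc2c([Li])c(OCOC)cc(C(C)C)c2)cc1C | intermediate
19 | 1-isopropyl-2-[5-isopropyl-3-(methoxymethoxy)-2-methylphenoxy]-3-(2-isopropyl-4-methoxy-5-methylphenoxy)-5-methoxy-4-methylbenzene | COc1cc(C(C)C)c(Oc2c(C)c(OC)cc(C(C)C)c2Oc2c(C)c(OCOC)cc(C(C)C)c2)cc1C | intermediate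
20 | 3-[6-isopropyl-2-(2-isopropyl-4-methoxy-5-methylphenoxy)-4-methoxy-3-methylphenoxy]-5-isopropyl-2-methylphenol | COc1cc(C(C)C)c(Oc2c(C)c(OC)cc(C(C)C)c2Oc2c(C)c(O)cc(C(C)C)c2)cc1C | intermediate
21 | CNP0335608.0, 2-[6-isopropyl-2-(2-isopropyl-4-methoxy-5-methylphenoxy)-4-methoxy-3-methylphenoxy]-6-isopropyl-3-methylcyclohexa-2,5-diene-1,4-dione | COc1cc(C(C)C)c(Oc2c(C)c(OC)cc(C(C)C)c2OC2=C(C)C(=O)C=C(C(C)C)C2=O)cc1C | target

## Step count and least certain steps

Total step count: 12. Longest linear sequence: 8 steps (steps 1, 2, 7, 8, 9, 10, 11, 12 from dione 1; the ring A branch, steps 5 to 12, is equally long).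

**Step 10 (key step).** The second metalation may stay incomplete, or lithiation may drift to a singly activated ring position or to the A5 methyl group, because B2 is crowded by two neighbouring aryloxy groups and the base is aggregated. That would give under- or mis-methylated mixtures that are hard to separate. The fallback splits the twofold metalation into two single ones and sets out from 15. Metalation of 15 at B2, its only doubly flanked position (n-BuLi, TMEDA, THF, 0 °C), and quenching with 12 should give the B2-methyl diaryl ether 1-(5-isopropyl-3-methoxy-2-methylphenoxy)-2-isopropyl-4-methoxy-5-methylbenzene F1. Bromination with NBS, now with B2 blocked, should give the B6 bromide F2. Copper coupling with 10 under the conditions of step 9 should give the mono-methyl triaryl ether F3. A single metalation at C3, between the aryloxy and methoxymethoxy groups, and quenching with 12 comes back to the route at 19.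

**Step 9.** Oxidative addition of the doubly ortho-substituted, electron-rich bromide to monovalent copper may be so slow that hydrodebromination and oxidative loss of the phenol outrun ether formation. The fallback reverses the polarity of the bond formation and sets out from 16 and 10. Bromine–lithium exchange on 16 (n-BuLi, THF, −78 °C), borylation with B(OMe)3 and oxidation with H2O2/NaOH should give the hindered phenol 2-(2-isopropyl-4-methoxy-5-methylphenoxy)-6-isopropyl-4-methoxyphenol F4. Phenol 10 is converted with Tf2O and pyridine into 3-isopropyl-5-(methoxymethoxy)phenyl trifluoromethanesulfonate F5. Palladium-catalysed C–O coupling of F4 with F5 (Pd(OAc)2, t-BuXPhos, K3PO4, toluene, 100 °C) comes back at 17. Here the hindered partner is the nucleophile, and bulk favours the C–O reductive elimination from divalent palladium.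

**Step 8.** Bromination may go to B4 (para to the aryloxy group), to B2 or onto ring A, because the para-directing advantage of methoxy over aryloxy is only moderate and B6 is flanked on both sides. The fallback sets the bromine before the ether is made and sets out from 5 and 14. Acetylation of 5 (Ac2O, pyridine) gives 3-isopropyl-5-methoxyphenyl acetate F6. Its NBS bromination should go para to the methoxy group, since acetoxy is a weak director, and give 2-bromo-3-isopropyl-5-methoxyphenyl acetate F7. Methanolysis (K2CO3, MeOH) gives 2-bromo-3-isopropyl-5-methoxyphenol F8. Copper coupling of F8 with iodide 14 (CuI, picolinic acid, K3PO4, DMSO, 80 °C), in which the iodide should react far faster than the flanked bromide, comes back at 16.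

**Step 4 (and step 2, same operation).** The silyl dienol ether may hydrolyse back to the enone before dehydrogenation, or DDQ may attack the electron-rich diene as an electrophile instead of abstracting hydride. In step 4 the vinylogous acetal may also be lost. The fallback gives up the enol ether route and sets out from 1. Catalytic dehydrogenation (Pd/C, mesitylene, reflux) should give 5-isopropylbenzene-1,3-diol F9. Monoalkylation with one equivalent of 6 (NaH, DMF, 0 °C) comes back at 10, and with one equivalent of 12 (K2CO3, acetone) at 5. Both are statistical; diol and bis-ether would be separated and recycled.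

**Step 12.** Oxygenation at C1, flanked by aryloxy and isopropyl, may be slow enough for phenoxyl radical coupling or ortho oxygenation to compete. The fallback introduces nitrogen first and sets out from 20. Nitrosation at C1 (NaNO2, HCl, EtOH/H2O, 0 °C) should give the 4-nitrosophenol F10 (tautomer of the quinone monooxime). Reduction with Na2S2O4 gives the 4-aminophenol F11. Oxidation with aqueous FeCl3 and hydrolysis of the quinone imine comes back at 21.

## Further compounds

F1 | step 10 | 1-(5-isopropyl-3-methoxy-2-methylphenoxy)-2-isopropyl-4-methoxy-5-methylbenzene | COc1cc(C(C)C)c(Oc2c(C)c(OC)cc(C(C)C)c2)cc1C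
F2 | step 10 | 2-bromo-1-isopropyl-3-(2-isopropyl-4-methoxy-5-methylphenoxy)-5-methoxy-4-methylbenzene | COc1cc(C(C)C)c(Oc2c(C)c(OC)cc(C(C)C)c2Br)cc1C
F3 | step 10 | 1-isopropyl-2-[3-isopropyl-5-(methoxymethoxy)phenoxy]-3-(2-isopropyl-4-methoxy-5-methylphenoxy)-5-methoxy-4-methylbenzene | COc1cc(C(C)C)c(Oc2c(C)c(OC)cc(C(C)C)c2Oc2cc(OCOC)cc(C(C)C)c2)cc1C
F4 | step 9 | 2-(2-isopropyl-4-methoxy-5-methylphenoxy)-6-isopropyl-4-methoxyphenol | COc1cc(C(C)C)c(Oc2cc(OC)cc(C(C)C)c2O)cc1C
F5 | step 9 | 3-isopropyl-5-(methoxymethoxy)phenyl trifluoromethanesulfonate | COCOc1cc(OS(=O)(=O)C(F)(F)F)cc(C(C)C)c1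
F6 | step 8 | 3-isopropyl-5-methoxyphenyl acetate | COc1cc(OC(C)=O)cc(C(C)C)c1
F7 | step 8 | 2-bromo-3-isopropyl-5-methoxyphenyl acetate | COc1cc(OC(C)=O)c(Br)c(C(C)C)c1
F8 | step 8 | 2-bromo-3-isopropyl-5-methoxyphenol | COc1cc(O)c(Br)c(C(C)C)c1
F9 | step 4 | 5-isopropylbenzene-1,3-diol | CC(C)c1cc(O)cc(O)c1
F10 | step 12 | 3-[6-isopropyl-2-(2-isopropyl-4-methoxy-5-methylphenoxy)-4-methoxy-3-methylphenoxy]-5-isopropyl-2-methyl-4-nitrosophenol | COc1cc(C(C)C)c(Oc2c(C)c(OC)cc(C(C)C)c2Oc2c(C)c(O)cc(C(C)C)c2N=O)cc1C
F11 | step 12 | 4-amino-3-[6-isopropyl-2-(2-isopropyl-4-methoxy-5-methylphenoxy)-4-methoxy-3-methylphenoxy]-5-isopropyl-2-methylphenol | COc1cc(C(C)C)c(Oc2c(C)c(OC)cc(C(C)C)c2Oc2c(C)c(O)cc(C(C)C)c2N)cc1C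
A1 | alternative 1 | Diels–Alder adduct, 6-methyl-4-nitro-3-isopropyl-1-(trimethylsilyloxy)cyclohex-1-ene with the ring A–ring B aryloxy group at C5 (racemic, relative configuration as written) | [O-][N+](=O)[C@H]1[C@H](Oc2c(C(C)C)cc(OC)c(C)c2Oc2cc(C)c(OC)cc2C(C)C)[C@@H](C)C(O[Si](C)(C)C)=C[C@H]1C(C)C
A2 | alternative 1 | (2Z,4E)-6-methyl-3-(trimethylsilyloxy)hepta-2,4-diene | C/C=C(\O[Si](C)(C)C)/C=C/C(C)C
A3 | alternative 1 | (E)-2-nitrovinyl ether of the ring A–ring B phenol | [O-][N+](=O)/C=C/Oc1c(C(C)C)cc(OC)c(C)c1Oc1cc(C)c(OC)cc1C(C)C
A4 | alternative 1 | 2-(2-isopropyl-4-methoxy-5-methylphenoxy)-6-isopropyl-4-methoxy-3-methylphenol | Oc1c(C(C)C)cc(OC)c(C)c1Oc1cc(C)c(OC)cc1C(C)C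
A5 | alternative 2 | 3-(2-isopropyl-4-methoxy-5-methylphenoxy)-5-isopropyl-4-(methoxymethoxy)-2-methylphenol | COCOc1c(C(C)C)cc(O)c(C)c1Oc1cc(C)c(OC)cc1C(C)C
A6 | alternative 2 | 3-(2-isopropyl-4-methoxy-5-methylphenoxy)-4-(methoxymethoxy)-2-methyl-4-(3-methylbut-1-en-2-yl)cyclobut-2-en-1-one (racemic) | O=C1C(C)=C(Oc2cc(C)c(OC)cc2C(C)C)C1(OCOC)C(=C)C(C)C
A7 | alternative 3 | 3-[6-isopropyl-2-(2-isopropyl-4-methoxy-5-methylphenoxy)-4-methoxy-3-methylphenoxy]-5-isopropyl-2-methylphenol (identical with 20) | COc1cc(C(C)C)c(Oc2c(C)c(OC)cc(C(C)C)c2Oc2c(C)c(O)cc(C(C)C)c2)cc1C
A8 | alternative 3 | 3-isopropylcyclobut-2-en-1-one | CC(C)C1=CC(=O)C1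
A9 | alternative 3 | 1-propynyl ether of phenol A4 | CC#COc1c(C(C)C)cc(OC)c(C)c1Oc1cc(C)c(OC)cc1C(C)C
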